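All constants are those of an exercise; no experiment stands behind them.

The reagent, charged at 1.00 equiv in all four set-ups, was the thing I followed, and spring was the flask I reckoned by hand.

    reagent + single product → bis adduct (k1 = 60 M⁻¹ s⁻¹)
    starting material + reagent → single product (k2 = 110 M⁻¹ s⁻¹)
    starting material + single product → side product (k3 = 22 M⁻¹ s⁻¹)

| flask | starting material | reagent | remark | time |
|---|---|---|---|---|
| summer | 2.0 mM | 1.00 equiv | one stirred flow tank at steady state, fed with the mixture as stated, mean residence time 2.5 min |  |
| dusk | 2.0 mM | 1.00 equiv (fed, over 1.25 min) | a stirred flask in which reagent is dosed at a steady rate over 1.25 min without added volume, worked up at 2.5 min | 2.5 min |
| spring | 2.0 mM | 1.00 equiv | everything together in a closed stirred flask, run for 2.5 min | 2.5 min |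
| autumn | 2.0 mM (fed, over 1.25 min) | 1.00 equiv | all but starting material at the start; starting material goes in evenly over 1.25 min, the run ends at 2.5 min | 2.5 min |

* the set-up with the highest share of single product in all that became single product or bis adduct or side product, at the outlet or at the end ("none" if the first two lie within 2 percentage points) (summer / dusk / spring / autumn / none)
* share of single product in all that became single product or bis adduct or side product, at the outlet or at the end, summer
* share of single product in all that became single product or bis adduct or side product, at the outlet or at the end, dusk
* share of single product in all that became single product or bis adduct or side product, at the outlet or at the end, spring
* share of single product in all that became single product or bis adduct or side product, at the outlet or at the end, autumn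

- in percentages every species weighs as the starting material in it: one side product counts as two
- the stated concentrations are those of everything mixed, before any reaction; amounts are the same in each set-up
- the feed brings no volume worth counting
- run time (dusk): 2.5 min

In the first instants of spring, the reagent met almost nothing but starting material, which had a half-life of 0.053 min by that step alone at the charged concentrations, far shorter than the run. In the middle, single product competed for the same reagent. Its own half-life against reagent as charged, 0.096 min, was also short beside the run, so the race would be settled early. The selectivity factor, second addition over first, was 0.545. I left the side-product step out of this race, which makes what follows an estimate: that step uses no reagent, but it does take starting material and single product.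

Dividing the balances of single product and starting material removed time, and the reagent balance then showed where the race stopped. Each bis adduct took a second reagent, so one starting material went without. I called L the fraction of the charge left as starting material when the reagent gave out, which is also the fraction become bis adduct. Two rounds of substitution gave 25.6%, with 48.8% as single product. At the end, the leftover starting material could pair with single product, each pair removing one of each, so I committed to a share of 23.1% for spring. I reckoned no other set-up.

The forecast named spring as best, with summer 19%, dusk 16%, spring 23% and autumn 12%: “Batch keeps the most because all its reagent is spent early”.

The simulation gave spring as best: summer 18.9%, dusk 16.4%, spring 23.8%, autumn 11.7%. Spring held 26.7% bis adduct at 2.50 min, with 0.013% of its reagent left, which lies 1.1 percentage points from L. Doubling L gives 51.2% of side product in spring once the leftover starting material has paired off, and at 25.0 min, with 0% starting material, it read 53.4%.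

L belongs to the moment the reagent gives out, so for spring read at 1.0 min, with 0.56% of its reagent left, it again put bis adduct near 25.6%. That flask held 26.3% bis adduct, and its share was 31.5%.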